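**Plan**

- Retrosynthetic cuts, in order: the C5'–C1'' aryl–alkenyl bond (Heck), the three phenol masks (benzyl ethers), the O1–C2 bond of ring C (acetal exchange), the C3–C1' bond (1,2-aryl shift) and the Cα=Cβ bond of a chalcone (Claisen–Schmidt).
- Enabling feature: ring B sits on C3 of the pyranone ring C, next to an unsubstituted C2 that is bonded to O1 and is at the aldehyde oxidation level. A 2'-hydroxychalcone holds the same aryl group on Cβ, so moving ring B from Cβ to Cα makes C3–C1' and turns Cβ into an acetal carbon, the future C2.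
- Forward order: rings A and B are bought as arenes. The ring B aldehyde (three steps from 5-bromovanillin) and the ring A ketone (one step) are joined to the chalcone, the three-carbon chain is rearranged with Tl(NO3)3, ring C is then closed by acid, the benzyl ethers are removed, and the side chain is attached last.
- Stereochemistry: the target has no stereocentre. Its E alkene comes from the syn-insertion/syn-β-hydride-elimination course of the Heck reaction, and the racemic α-carbon made in the key step vanishes when ring C becomes aromatic.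

Key step: step 6

Remark: isoflavone numbering is used for the chromenones (ring B positions primed); in the chalcone the ketone-derived ring A carries the primed numbers and the aldehyde-derived ring B the unprimed ones.

**Route**

Step 1
Reactants: 1 5-bromovanillin (3-bromo-4-hydroxy-5-methoxybenzaldehyde)
Product: 2 3-bromo-4,5-dihydroxybenzaldehyde
Conditions: BBr3 (2.5 equiv), CH2Cl2, −78 °C to rt; then ice-water
Reagents that add atoms: none
Why: Lewis acid ether cleavage (BBr3 demethylation): boron binds the methoxy oxygen and bromide removes the methyl group by SN2 attack, while the aldehyde and the aryl bromide are untouched at low temperature.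

Step 2
Reactants: 2 3-bromo-4,5-dihydroxybenzaldehyde
Product: 3 3-bromo-5-hydroxy-4-methoxybenzaldehyde
Conditions: MeI (1.05 equiv), Li2CO3 (1.2 equiv), DMF, 40 °C
Reagents that add atoms: iodomethane, CI
Why: Regioselective Williamson etherification: the 4-OH, para to the formyl group and ortho to bromine, is the more acidic hydroxyl, so the weak base Li2CO3 forms only the 4-phenoxide and one equivalent of MeI methylates it, leaving the 5-OH free.

Step 3
Reactants: 3 3-bromo-5-hydroxy-4-methoxybenzaldehyde; 4 benzyl bromide
Product: 5 3-(benzyloxy)-5-bromo-4-methoxybenzaldehyde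
Conditions: K2CO3, DMF, rt
Reagents that add atoms: none
Why: Williamson etherification of the only remaining phenol with a reactive benzylic halide; nothing else in 3 is alkylated under carbonate conditions.

Step 4
Reactants: 6 2',4',6'-trihydroxyacetophenone; 4 benzyl bromide (2.1 equiv)
Product: 7 1-[2,4-bis(benzyloxy)-6-hydroxyphenyl]ethan-1-one
Conditions: K2CO3 (2.2 equiv), DMF, rt
Reagents that add atoms: none
Why: Williamson etherification: the 4-OH and one of the two equivalent ortho hydroxyls are benzylated, whereas the last ortho hydroxyl, locked in a hydrogen bond to the ketone, is the least nucleophilic and should stay free when two equivalents of halide are used.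

Step 5
Reactants: 7 1-[2,4-bis(benzyloxy)-6-hydroxyphenyl]ethan-1-one; 5 3-(benzyloxy)-5-bromo-4-methoxybenzaldehyde
Product: 8 (E)-1-[2,4-bis(benzyloxy)-6-hydroxyphenyl]-3-[3-(benzyloxy)-5-bromo-4-methoxyphenyl]prop-2-en-1-one
Conditions: KOH (50% aq, excess), EtOH/THF, rt; then dilute HCl
Reagents that add atoms: none
Why: Claisen–Schmidt (crossed aldol) condensation: the methyl ketone enolate adds to the non-enolisable aldehyde and E1cB loss of water gives the conjugated enone as the thermodynamically favoured E isomer, the chelated 2'-phenoxide and the 6'-benzyloxy group keeping the chalcone open rather than closed to a flavanone.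

Step 6
Reactants: 8 (E)-1-[2,4-bis(benzyloxy)-6-hydroxyphenyl]-3-[3-(benzyloxy)-5-bromo-4-methoxyphenyl]prop-2-en-1-one
Product: 9 rac-1-[2,4-bis(benzyloxy)-6-hydroxyphenyl]-2-[3-(benzyloxy)-5-bromo-4-methoxyphenyl]-3,3-dimethoxypropan-1-one
Conditions: Tl(NO3)3·3H2O (1.2 equiv), MeOH/HC(OMe)3 (1:1), CH2Cl2 cosolvent, rt; filter off TlNO3, aq NaHCO3
Reagents that add atoms: methanol, CO
Why: This is the known oxidative rearrangement of chalcones to 1,2-diaryl-3,3-dimethoxypropan-1-ones by trivalent thallium, the laboratory counterpart of the biosynthetic aryl shift: methoxythallation of the enone C=C puts a methoxy group on the benzylic β-carbon and thallium on the α-carbon. Loss of monovalent thallium is assisted by ring B through a bridged phenonium ion, which opens to the methoxy-stabilised oxocarbenium ion at the former β-carbon, and methanol traps it as the dimethyl acetal. Only the Cα–C1 (ring B) bond, the future C3–C1' bond, is formed and no ring is closed. The new α-stereocentre arises without control (racemic) and is erased when ring C is aromatised in step 7. The step needs aryl migration to outrun oxidative cyclisation through the free 2'-OH (aurone or flavone) and oxidation of the electron-rich ring A; the 4-OMe para to the migrating carbon raises the migratory aptitude of ring B, the 2'-OH is held in a hydrogen bond to the carbonyl, and methanol with trimethyl orthoformate (which also removes the water of crystallisation) supplies the trapping nucleophile in large excess. Benzyl ethers and the aryl bromide are inert to Tl(NO3)3.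

Step 7
Reactants: 9 rac-1-[2,4-bis(benzyloxy)-6-hydroxyphenyl]-2-[3-(benzyloxy)-5-bromo-4-methoxyphenyl]-3,3-dimethoxypropan-1-one
Product: 11 5,7-bis(benzyloxy)-3-[3-(benzyloxy)-5-bromo-4-methoxyphenyl]-4H-chromen-4-one, via 2-methoxyisoflavanone 10 (not isolated)
Conditions: conc. HCl (cat.), MeOH/THF, 60 °C
Reagents that add atoms: none
Why: Acid-catalysed acetal exchange followed by elimination: the 2'-OH attacks the oxocarbenium ion derived from the dimethyl acetal (6-exo-trig) to give the 2-methoxyisoflavanone, which loses methanol through its enol to form the aromatic 4-pyranone ring C and so removes the α-stereocentre.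

Step 8
Reactants: 11 5,7-bis(benzyloxy)-3-[3-(benzyloxy)-5-bromo-4-methoxyphenyl]-4H-chromen-4-one
Product: 12 3-(3-bromo-5-hydroxy-4-methoxyphenyl)-5,7-dihydroxy-4H-chromen-4-one
Conditions: BCl3 (6 equiv), pentamethylbenzene (9 equiv), CH2Cl2, −78 °C; then H2O
Reagents that add atoms: none
Why: Lewis acid debenzylation with a cation scavenger: BCl3 ionises the aryl benzyl ethers and pentamethylbenzene captures the benzyl cations by Friedel–Crafts alkylation, so ring A is not C-benzylated, and at −78 °C the methyl ether and the C–Br bond (which hydrogenolysis would not spare) should be kept.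

Step 9
Reactants: 12 3-(3-bromo-5-hydroxy-4-methoxyphenyl)-5,7-dihydroxy-4H-chromen-4-one; 13 2-methylbut-3-en-2-ol (4 equiv)
Product: 14 5,7-dihydroxy-3-{3-hydroxy-5-[(E)-3-hydroxy-3-methylbut-1-en-1-yl]-4-methoxyphenyl}-4H-chromen-4-one
Conditions: Pd(OAc)2 (10 mol %), P(o-tol)3 (20 mol %), Et3N, DMF, 100 °C, argon
Reagents that add atoms: none
Why: Mizoroki–Heck reaction: zerovalent palladium formed from Pd(OAc)2 and the phosphine inserts into the C–Br bond, syn-carbopalladation places the aryl group on the terminal alkene carbon, and syn β-hydride elimination, possible only towards the benzylic carbon because the carbinol carbon bears no hydrogen, gives the E styrene, while the basic medium spares the acid-labile tertiary allylic alcohol and tolerates the free phenols.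

**Compound list**

1 | 5-bromovanillin (3-bromo-4-hydroxy-5-methoxybenzaldehyde) | COc1cc(C=O)cc(Br)c1O | starting material
2 | 3-bromo-4,5-dihydroxybenzaldehyde | O=Cc1cc(O)c(O)c(Br)c1 | intermediate
3 | 3-bromo-5-hydroxy-4-methoxybenzaldehyde | COc1c(O)cc(C=O)cc1Br | intermediate
4 | benzyl bromide | BrCc1ccccc1 | starting material
5 | 3-(benzyloxy)-5-bromo-4-methoxybenzaldehyde | COc1c(OCc2ccccc2)cc(C=O)cc1Br | intermediate
6 | 2',4',6'-trihydroxyacetophenone | CC(=O)c1c(O)cc(O)cc1O | starting material
7 | 1-[2,4-bis(benzyloxy)-6-hydroxyphenyl]ethan-1-one | CC(=O)c1c(O)cc(OCc2ccccc2)cc1OCc1ccccc1 | intermediate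
8 | (E)-1-[2,4-bis(benzyloxy)-6-hydroxyphenyl]-3-[3-(benzyloxy)-5-bromo-4-methoxyphenyl]prop-2-en-1-one | COc1c(OCc2ccccc2)cc(/C=C/C(=O)c2c(O)cc(OCc3ccccc3)cc2OCc2ccccc2)cc1Br | intermediate
9 | rac-1-[2,4-bis(benzyloxy)-6-hydroxyphenyl]-2-[3-(benzyloxy)-5-bromo-4-methoxyphenyl]-3,3-dimethoxypropan-1-one (racemic at C2) | COC(OC)C(c1cc(OCc2ccccc2)c(OC)c(Br)c1)C(=O)c1c(O)cc(OCc2ccccc2)cc1OCc1ccccc1 | intermediate
10 | 5,7-bis(benzyloxy)-3-[3-(benzyloxy)-5-bromo-4-methoxyphenyl]-2-methoxy-2,3-dihydro-4H-chromen-4-one (racemic mixture of C2/C3 diastereomers, not isolated) | COC1Oc2cc(OCc3ccccc3)cc(OCc3ccccc3)c2C(=O)C1c1cc(OCc2ccccc2)c(OC)c(Br)c1 | intermediate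
11 | 5,7-bis(benzyloxy)-3-[3-(benzyloxy)-5-bromo-4-methoxyphenyl]-4H-chromen-4-one | COc1c(OCc2ccccc2)cc(-c2coc3cc(OCc4ccccc4)cc(OCc4ccccc4)c3c2=O)cc1Br | intermediate
12 | 3-(3-bromo-5-hydroxy-4-methoxyphenyl)-5,7-dihydroxy-4H-chromen-4-one | COc1c(O)cc(-c2coc3cc(O)cc(O)c3c2=O)cc1Br | intermediate
13 | 2-methylbut-3-en-2-ol | C=CC(C)(C)O | starting material
14 | 5,7-dihydroxy-3-{3-hydroxy-5-[(E)-3-hydroxy-3-methylbut-1-en-1-yl]-4-methoxyphenyl}-4H-chromen-4-one | COc1c(O)cc(-c2coc3cc(O)cc(O)c3c2=O)cc1/C=C/C(C)(C)O | target

**Step count**

Total steps: 9. Longest linear sequence: 8 (steps 1, 2, 3, 5, 6, 7, 8, 9).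

**Steps most likely to fail, with fallbacks**

Step 6. Oxidative cyclisation through the free 2'-hydroxyl (aurone or flavone formation), or oxidation of the electron-rich ring A, may outrun the aryl migration. The fallback sets out from 8 and masks the phenol before the oxidation. Acetylation (Ac2O, Et3N, DMAP, CH2Cl2) should give (E)-3,5-bis(benzyloxy)-2-{3-[3-(benzyloxy)-5-bromo-4-methoxyphenyl]prop-2-enoyl}phenyl acetate F1. The same Tl(NO3)3·3H2O treatment in MeOH/HC(OMe)3, now with no nucleophilic phenol and a less electron-rich ring A, should give rac-3,5-bis(benzyloxy)-2-{2-[3-(benzyloxy)-5-bromo-4-methoxyphenyl]-3,3-dimethoxypropanoyl}phenyl acetate F2. Warm HCl/MeOH then removes the acetate by methanolysis and closes ring C in the same flask, so the fallback comes back to the route at 11.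

Step 9. Oxidative addition into the electron-rich bromoarene may be slow once the phenols are deprotonated, which would invite catalyst decomposition, protodebromination, or dehydration of the tertiary allylic alcohol on prolonged heating. The fallback sets out from 12 and couples a protected substrate. Ac2O/pyridine should give 3-[3-(acetyloxy)-5-bromo-4-methoxyphenyl]-4-oxo-4H-chromene-5,7-diyl diacetate F3. The Heck reaction with 13 under the same Pd(OAc)2/P(o-tol)3/Et3N conditions, now on a neutral and less electron-rich bromide, should give 3-{3-(acetyloxy)-5-[(E)-3-hydroxy-3-methylbut-1-en-1-yl]-4-methoxyphenyl}-4-oxo-4H-chromene-5,7-diyl diacetate F4. K2CO3 in MeOH at 0 °C removes the acetates without touching the allylic alcohol, and the fallback comes back to the route at 14.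

Step 2. Methylation may occur at the wrong hydroxyl or twice. The fallback sets out from 2 and reverses the order of the two alkylations, using the opposite selectivity of the dianion. NaH (2.2 equiv) in DMSO followed by one equivalent of benzyl bromide should alkylate the more nucleophilic 5-phenoxide (meta to the formyl group and not flanked by bromine) to give 3-(benzyloxy)-5-bromo-4-hydroxybenzaldehyde F5. Methylation of the remaining 4-OH (MeI, K2CO3, DMF) then gives the aldehyde directly, so the fallback bypasses 3 and comes back to the route at 5.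

**Further compounds**

F1 | step 6 | (E)-3,5-bis(benzyloxy)-2-{3-[3-(benzyloxy)-5-bromo-4-methoxyphenyl]prop-2-enoyl}phenyl acetate | COc1c(OCc2ccccc2)cc(/C=C/C(=O)c2c(OC(C)=O)cc(OCc3ccccc3)cc2OCc2ccccc2)cc1Br
F2 | step 6 | rac-3,5-bis(benzyloxy)-2-{2-[3-(benzyloxy)-5-bromo-4-methoxyphenyl]-3,3-dimethoxypropanoyl}phenyl acetate | COC(OC)C(c1cc(OCc2ccccc2)c(OC)c(Br)c1)C(=O)c1c(OC(C)=O)cc(OCc2ccccc2)cc1OCc1ccccc1
F3 | step 9 | 3-[3-(acetyloxy)-5-bromo-4-methoxyphenyl]-4-oxo-4H-chromene-5,7-diyl diacetate | COc1c(OC(C)=O)cc(-c2coc3cc(OC(C)=O)cc(OC(C)=O)c3c2=O)cc1Br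
F4 | step 9 | 3-{3-(acetyloxy)-5-[(E)-3-hydroxy-3-methylbut-1-en-1-yl]-4-methoxyphenyl}-4-oxo-4H-chromene-5,7-diyl diacetate | COc1c(OC(C)=O)cc(-c2coc3cc(OC(C)=O)cc(OC(C)=O)c3c2=O)cc1/C=C/C(C)(C)O
F5 | step 2 | 3-(benzyloxy)-5-bromo-4-hydroxybenzaldehyde | O=Cc1cc(Br)c(O)c(OCc2ccccc2)c1
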